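**Plan**

- Numbering: ring A is the benzoate ring (C1 CO2Me, C2 OH, C4 CH3, C6 aryloxy); ring B carries the ether oxygen at C1', CH2OH at C2', OCH3 at C4' and the prenyl ether at C6'.
- The retrosynthesis first adjusts the silyl ether and the ester oxidation level, then cuts C1–CHO and C2–O of ring A together, leading back to a 3-aryloxy-5-methylbenzyne and DMF. This is possible because C1 and C2 are neighbours and the C6 aryloxy group beside C1 polarises the C1–C2 aryne.
- The aryne precursor (silyl triflate) comes from a ring A phenol by carbamate-directed silylation. The diaryl ether bond C6–O–C1' is cut next (copper-catalysed coupling of a ring B phenol with 1-bromo-3-iodo-5-methylbenzene). Ring B is cut at C2'–CH2O (ortho-formylation), at C1'–O (from a bromide) and at the prenyl ether.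
- Forward: ring B phenol (steps 1–5), diaryl ether (6), ring A phenol to silyl triflate (7–10), aryne/DMF insertion (11), oxidation, methylation, desilylation (12–14). Both rings are bought as arenes; no ring is formed.
- Stereochemistry: none; the target is achiral and the prenyl alkene has no E/Z isomers.

Key step: step 11

Assumption: 2-bromo-5-methoxyphenol, prenyl bromide and 1-bromo-3-iodo-5-methylbenzene are taken as purchasable. "Prenyl" means 3-methylbut-2-en-1-yl, and "ArB" means the ring B aryl group 4-methoxy-6-(prenyloxy)-2-[(triisopropylsilyloxy)methyl]phenyl, bonded through its C1'.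

**Route**

Step 1
Reactants: 1 2-bromo-5-methoxyphenol; 2 prenyl bromide
Product: 3 1-bromo-4-methoxy-2-(prenyloxy)benzene
Conditions: K2CO3, DMF, 23 °C
Reagents that add atoms: none
Why: Williamson etherification of the phenoxide with the primary allylic bromide should proceed cleanly by SN2 at oxygen in a dipolar aprotic solvent.

Step 2
Reactants: 3 1-bromo-4-methoxy-2-(prenyloxy)benzene
Product: 6 4-methoxy-2-(prenyloxy)phenol, via aryllithium 4 (not isolated), via lithium aryltrimethoxyborate 5 (not isolated)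
Conditions: n-BuLi, THF, −78 °C; B(OMe)3, −78 → 23 °C; 30% H2O2, aq. NaOH, 0 °C
Reagents that add atoms: hydrogen peroxide, OO
Why: Bromine–lithium exchange at −78 °C is faster than any reaction of the allylic ether, and borylation followed by alkaline peroxide oxidation (1,2-shift of the aryl group from boron to oxygen) should give the phenol while the trisubstituted alkene, inert to basic hydrogen peroxide, stays intact.

Step 3
Reactants: 6 4-methoxy-2-(prenyloxy)phenol
Product: 7 2-hydroxy-5-methoxy-3-(prenyloxy)benzaldehyde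
Conditions: MgCl2, Et3N, (CH2O)n, MeCN, reflux; then aq. HCl
Reagents that add atoms: paraformaldehyde (formaldehyde unit), C=O
Why: The magnesium-mediated ortho-formylation of phenols (Casnati–Skattebøl reaction) delivers formaldehyde inside the magnesium phenoxide chelate to the only free ortho position, and a second formaldehyde oxidises the benzylic alkoxide to the aldehyde by Oppenauer-type hydride transfer.

Step 4
Reactants: 7 2-hydroxy-5-methoxy-3-(prenyloxy)benzaldehyde
Product: 8 2-(hydroxymethyl)-4-methoxy-6-(prenyloxy)phenol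
Conditions: NaBH4, MeOH, 0 °C
Reagents that add atoms: none
Why: Borohydride reduction of the aldehyde is chemoselective and should leave the prenyl ether untouched.

Step 5
Reactants: 8 2-(hydroxymethyl)-4-methoxy-6-(prenyloxy)phenol
Product: 9 4-methoxy-6-(prenyloxy)-2-[(triisopropylsilyloxy)methyl]phenol
Conditions: TIPSCl (1.05 equiv), imidazole, CH2Cl2, 0 °C
Reagents that add atoms: triisopropylsilyl chloride, CC(C)[Si](Cl)(C(C)C)C(C)C
Why: Selective silylation of the primary benzylic hydroxyl is expected because the phenol is flanked by two ortho substituents and reacts poorly with the bulky silyl chloride.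

Step 6
Reactants: 9 4-methoxy-6-(prenyloxy)-2-[(triisopropylsilyloxy)methyl]phenol; 10 1-bromo-3-iodo-5-methylbenzene
Product: 11 1-bromo-3-(ArB-oxy)-5-methylbenzene
Conditions: CuI (10 mol %), picolinic acid (20 mol %), K3PO4, DMSO, 80 °C
Reagents that add atoms: none
Why: The copper-catalysed Ullmann-type diaryl ether synthesis with picolinic acid as ligand tolerates doubly ortho-substituted phenols, and monovalent copper inserts into the C–I bond much faster than into the C–Br bond, so only the iodide should be displaced.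

Step 7
Reactants: 11 1-bromo-3-(ArB-oxy)-5-methylbenzene
Product: 14 3-(ArB-oxy)-5-methylphenol, via aryllithium 12 (not isolated), via lithium aryltrimethoxyborate 13 (not isolated)
Conditions: n-BuLi, THF, −78 °C; B(OMe)3, −78 → 23 °C; 30% H2O2, aq. NaOH, 0 °C
Reagents that add atoms: hydrogen peroxide, OO
Why: The same bromine–lithium exchange, borylation and oxidation sequence as in step 2 should convert the remaining C–Br bond into the phenol, since the silyl ether, the prenyl ether and the diaryl ether are all stable to n-BuLi at −78 °C and to basic peroxide.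

Step 8
Reactants: 14 3-(ArB-oxy)-5-methylphenol
Product: 15 3-(ArB-oxy)-5-methylphenyl N-isopropylcarbamate
Conditions: i-PrNCO, Et3N (cat.), CH2Cl2, 23 °C
Reagents that add atoms: isopropyl isocyanate, CC(C)N=C=O
Why: Base-catalysed addition of the phenol to the isocyanate gives the N-isopropyl carbamate, a directing group for ortho-metalation that can later be removed without hydrolysis.

Step 9
Reactants: 15 3-(ArB-oxy)-5-methylphenyl N-isopropylcarbamate
Product: 19 3-(ArB-oxy)-5-methyl-2-(trimethylsilyl)phenyl N-isopropylcarbamate, via N-silyl carbamate 16 (not isolated), via ortho-lithiated carbamate 17 (not isolated), via C-silylated N-silyl carbamate 18 (not isolated)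
Conditions: TBSOTf, TMEDA, Et2O, 0 → 23 °C; n-BuLi (2 equiv), TMEDA, −78 °C; TMSCl, −78 → 23 °C; aq. NaHSO4
Reagents that add atoms: chlorotrimethylsilane, C[Si](C)(C)Cl
Why: Directed ortho-metalation of the transiently N-silylated carbamate should occur at the ring A carbon between the carbamate and the aryloxy group, which is the most acidic site and is held by the coordinating carbamate, and silylation followed by acidic work-up returns the N–H carbamate.

Step 10
Reactants: 19 3-(ArB-oxy)-5-methyl-2-(trimethylsilyl)phenyl N-isopropylcarbamate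
Product: 21 3-(ArB-oxy)-5-methyl-2-(trimethylsilyl)phenyl trifluoromethanesulfonate, via silylphenol 20 (not isolated)
Conditions: DBU, Et2NH, MeCN, 40 °C; then PhNTf2, 23 °C
Reagents that add atoms: N-phenylbis(trifluoromethanesulfonimide), O=S(=O)(N(c1ccccc1)S(=O)(=O)C(F)(F)F)C(F)(F)F
Why: DBU removes the carbamate N–H and the phenoxide leaves by E1cB elimination of isopropyl isocyanate, which diethylamine traps as a urea, and the phenoxide is triflated in the same flask so that the aryl–silicon bond never meets protic acid.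

Step 11
Reactants: 21 3-(ArB-oxy)-5-methyl-2-(trimethylsilyl)phenyl trifluoromethanesulfonate; 22 N,N-dimethylformamide
Product: 26 2-(ArB-oxy)-6-hydroxy-4-methylbenzaldehyde, via aryne 23 (not isolated), via benzoxete 24 (not isolated), via quinone methide 25 (not isolated)
Conditions: CsF, DMF (solvent and reactant), 23 °C; then H2O
Reagents that add atoms: water, O
Why: Fluoride attacks silicon and triflate leaves to give aryne 23, the carbonyl oxygen of DMF adds to the aryne carbon remote from the aryloxy group, the aryl anion formed beside that group attacks the iminium carbon to close benzoxete 24, this opens to the aminomethylene quinone methide 25, and water hydrolyses 25 to the phenol and the aldehyde. The closest known reaction type is the formal insertion of arynes into the C=O bond of formamides, which gives salicylaldehydes after hydrolysis and is regioselective for 3-alkoxyarynes. The only ring closed is the transient four-membered oxete (4-exo-trig attack of the aryl anion on the iminium carbon), which reopens at once, so no new ring remains in the product. No stereocentre is formed. The step needs regioselective addition to the unsymmetrical aryne, and the inductively withdrawing aryloxy group at C6 secures it by stabilising negative charge at the adjacent C1, so that oxygen ends up at C2 and the formyl carbon at C1. DMF as solvent should outrun any intramolecular capture of the aryne by ring B or the prenyl group, and the primary triisopropylsilyl ether should withstand CsF at ambient temperature.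

Step 12
Reactants: 26 2-(ArB-oxy)-6-hydroxy-4-methylbenzaldehyde
Product: 27 2-(ArB-oxy)-6-hydroxy-4-methylbenzoic acid
Conditions: NaClO2, NaH2PO4, 2-methyl-2-butene (large excess), t-BuOH/H2O, 0 → 23 °C
Reagents that add atoms: sodium chlorite, [Na+].[O-]Cl=O
Why: The Pinnick oxidation converts the aldehyde to the acid through addition of chlorous acid and fragmentation, and the excess 2-methyl-2-butene removes hypochlorous acid before it can chlorinate the electron-rich rings or the prenyl alkene.

Step 13
Reactants: 27 2-(ArB-oxy)-6-hydroxy-4-methylbenzoic acid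
Product: 28 methyl 2-(ArB-oxy)-6-hydroxy-4-methylbenzoate
Conditions: MeI, KHCO3, DMF, 23 °C
Reagents that add atoms: iodomethane, CI
Why: Bicarbonate deprotonates only the carboxylic acid, so SN2 methylation of the carboxylate gives the ester and leaves the hydrogen-bonded phenol free.

Step 14
Reactants: 28 methyl 2-(ArB-oxy)-6-hydroxy-4-methylbenzoate
Product: 29 methyl 2-hydroxy-6-[2-(hydroxymethyl)-4-methoxy-6-(prenyloxy)phenoxy]-4-methylbenzoate
Conditions: TBAF, AcOH, THF, 0 → 23 °C
Reagents that add atoms: none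
Why: Fluoride cleaves the Si–O bond of the primary silyl ether, and the acetic acid buffer keeps the salicylate ester and the phenol from base-induced side reactions.

**Compound list**

1 | 2-bromo-5-methoxyphenol | COc1ccc(Br)c(O)c1 | starting material
2 | prenyl bromide (1-bromo-3-methylbut-2-ene) | CC(C)=CCBr | starting material
3 | 1-bromo-4-methoxy-2-(prenyloxy)benzene | COc1ccc(Br)c(OCC=C(C)C)c1 | intermediate
4 | 4-methoxy-2-(prenyloxy)phenyllithium | COc1ccc([Li])c(OCC=C(C)C)c1 | intermediate
5 | lithium trimethoxy[4-methoxy-2-(prenyloxy)phenyl]borate | [Li+].CO[B-](OC)(OC)c1ccc(OC)cc1OCC=C(C)C | intermediate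
6 | 4-methoxy-2-(prenyloxy)phenol | COc1ccc(O)c(OCC=C(C)C)c1 | intermediate
7 | 2-hydroxy-5-methoxy-3-(prenyloxy)benzaldehyde | COc1cc(OCC=C(C)C)c(O)c(C=O)c1 | intermediate
8 | 2-(hydroxymethyl)-4-methoxy-6-(prenyloxy)phenol | COc1cc(CO)c(O)c(OCC=C(C)C)c1 | intermediate
9 | 4-methoxy-6-(prenyloxy)-2-[(triisopropylsilyloxy)methyl]phenol | COc1cc(CO[Si](C(C)C)(C(C)C)C(C)C)c(O)c(OCC=C(C)C)c1 | intermediate
10 | 1-bromo-3-iodo-5-methylbenzene | Cc1cc(Br)cc(I)c1 | starting material
11 | 1-bromo-3-(ArB-oxy)-5-methylbenzene | Cc1cc(Br)cc(Oc2c(CO[Si](C(C)C)(C(C)C)C(C)C)cc(OC)cc2OCC=C(C)C)c1 | intermediate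
12 | 3-(ArB-oxy)-5-methylphenyllithium | Cc1cc([Li])cc(Oc2c(CO[Si](C(C)C)(C(C)C)C(C)C)cc(OC)cc2OCC=C(C)C)c1 | intermediate
13 | lithium [3-(ArB-oxy)-5-methylphenyl]trimethoxyborate | [Li+].CO[B-](OC)(OC)c1cc(C)cc(Oc2c(CO[Si](C(C)C)(C(C)C)C(C)C)cc(OC)cc2OCC=C(C)C)c1 | intermediate
14 | 3-(ArB-oxy)-5-methylphenol | Cc1cc(O)cc(Oc2c(CO[Si](C(C)C)(C(C)C)C(C)C)cc(OC)cc2OCC=C(C)C)c1 | intermediate
15 | 3-(ArB-oxy)-5-methylphenyl N-isopropylcarbamate | Cc1cc(OC(=O)NC(C)C)cc(Oc2c(CO[Si](C(C)C)(C(C)C)C(C)C)cc(OC)cc2OCC=C(C)C)c1 | intermediate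
16 | 3-(ArB-oxy)-5-methylphenyl N-(tert-butyldimethylsilyl)-N-isopropylcarbamate | Cc1cc(OC(=O)N(C(C)C)[Si](C)(C)C(C)(C)C)cc(Oc2c(CO[Si](C(C)C)(C(C)C)C(C)C)cc(OC)cc2OCC=C(C)C)c1 | intermediate
17 | 2-lithio derivative of 16 (lithium on the ring A carbon between the two oxygens) | Cc1cc(OC(=O)N(C(C)C)[Si](C)(C)C(C)(C)C)c([Li])c(Oc2c(CO[Si](C(C)C)(C(C)C)C(C)C)cc(OC)cc2OCC=C(C)C)c1 | intermediate
18 | 3-(ArB-oxy)-5-methyl-2-(trimethylsilyl)phenyl N-(tert-butyldimethylsilyl)-N-isopropylcarbamate | Cc1cc(OC(=O)N(C(C)C)[Si](C)(C)C(C)(C)C)c([Si](C)(C)C)c(Oc2c(CO[Si](C(C)C)(C(C)C)C(C)C)cc(OC)cc2OCC=C(C)C)c1 | intermediate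
19 | 3-(ArB-oxy)-5-methyl-2-(trimethylsilyl)phenyl N-isopropylcarbamate | Cc1cc(OC(=O)NC(C)C)c([Si](C)(C)C)c(Oc2c(CO[Si](C(C)C)(C(C)C)C(C)C)cc(OC)cc2OCC=C(C)C)c1 | intermediate
20 | 3-(ArB-oxy)-5-methyl-2-(trimethylsilyl)phenol | Cc1cc(O)c([Si](C)(C)C)c(Oc2c(CO[Si](C(C)C)(C(C)C)C(C)C)cc(OC)cc2OCC=C(C)C)c1 | intermediate
21 | 3-(ArB-oxy)-5-methyl-2-(trimethylsilyl)phenyl trifluoromethanesulfonate | Cc1cc(OS(=O)(=O)C(F)(F)F)c([Si](C)(C)C)c(Oc2c(CO[Si](C(C)C)(C(C)C)C(C)C)cc(OC)cc2OCC=C(C)C)c1 | intermediate
22 | N,N-dimethylformamide | CN(C)C=O | starting material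
23 | 3-(ArB-oxy)-5-methylbenzyne (triple bond between the former C–OTf and C–Si carbons) | CC1=CC#CC(Oc2c(CO[Si](C(C)C)(C(C)C)C(C)C)cc(OC)cc2OCC=C(C)C)=C1 | intermediate
24 | 2-(dimethylamino)-2H-benzoxete fused to ring A (ring oxygen on the carbon remote from the ArB-oxy group; racemic) | CN(C)C1Oc2cc(C)cc(Oc3c(CO[Si](C(C)C)(C(C)C)C(C)C)cc(OC)cc3OCC=C(C)C)c12 | intermediate
25 | 5-(ArB-oxy)-6-[(dimethylamino)methylidene]-3-methylcyclohexa-2,4-dien-1-one | CN(C)C=C1C(=O)C=C(C)C=C1Oc2c(CO[Si](C(C)C)(C(C)C)C(C)C)cc(OC)cc2OCC=C(C)C | intermediate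
26 | 2-(ArB-oxy)-6-hydroxy-4-methylbenzaldehyde | Cc1cc(O)c(C=O)c(Oc2c(CO[Si](C(C)C)(C(C)C)C(C)C)cc(OC)cc2OCC=C(C)C)c1 | intermediate
27 | 2-(ArB-oxy)-6-hydroxy-4-methylbenzoic acid | Cc1cc(O)c(C(=O)O)c(Oc2c(CO[Si](C(C)C)(C(C)C)C(C)C)cc(OC)cc2OCC=C(C)C)c1 | intermediate
28 | methyl 2-(ArB-oxy)-6-hydroxy-4-methylbenzoate | COC(=O)c1c(O)cc(C)cc1Oc2c(CO[Si](C(C)C)(C(C)C)C(C)C)cc(OC)cc2OCC=C(C)C | intermediate
29 | methyl 2-hydroxy-6-[2-(hydroxymethyl)-4-methoxy-6-(prenyloxy)phenoxy]-4-methylbenzoate (CNP0532721.0) | COC(=O)c1c(O)cc(C)cc1Oc1c(CO)cc(OC)cc1OCC=C(C)C | target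

**Step count and risks**

Total step count: 14. Longest linear sequence: 14 (steps 1–14 from compound 1).

Steps most likely to fail:

1. Step 9 (directed silylation). The base may deprotonate elsewhere: at the other ortho position of ring A, at the ring B carbon between the two alkoxy groups, or at an O–CH2 group. N-silylation may also be incomplete. The fallback sets out from bromide 11 and uses the bromine atom, not a carbamate, to fix the site. Lithium diisopropylamide is added to 11 and TMSCl in THF at −78 °C. It removes the proton between bromine and the aryloxy group to give the 2-lithio bromide F1, which is silylated in the flask to [2-bromo-6-(ArB-oxy)-4-methylphenyl]trimethylsilane F2. Bromine–lithium exchange with n-BuLi gives the aryllithium F3, B(OMe)3 gives the lithium aryltrimethoxyborate F4, and H2O2/NaOH should give silylphenol 20. Triflation of 20 with PhNTf2 and DBU in MeCN comes back to the route at 21.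

2. Step 6 (diaryl ether coupling). C–O bond formation may be slow at the doubly ortho-substituted phenoxide, and the 2-(silyloxymethyl)phenoxide may lose silanolate on heating (quinone methide formation). The fallback sets out from 10 and aldehyde 7 and is a metal-free arylation at the aldehyde stage. Oxidation of 10 with mCPBA and TsOH in MeCN gives the hydroxy(tosyloxy)iodoarene F5 (trivalent iodine). Adding 1,3,5-trimethoxybenzene to the same flask gives (3-bromo-5-methylphenyl)(2,4,6-trimethoxyphenyl)iodonium tosylate F6. Phenol 7 with F6 and K2CO3 in MeCN should transfer the less electron-rich aryl group to oxygen and give 2-(3-bromo-5-methylphenoxy)-5-methoxy-3-(prenyloxy)benzaldehyde F7. NaBH4 reduction gives the benzylic alcohol F8, and TIPSCl/imidazole comes back to the route at 11.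

3. Step 11 (aryne insertion). The formamide oxygen may add to the wrong aryne carbon, ring B or the prenyl group may capture the aryne, or fluoride may cleave the silyl ether and the alkoxide then add to the aryne. The fallback sets out from carbamate 15 and forms the same two bonds by directed metalation. N-silylation and ortho-lithiation as in step 9 (through 16 and 17) are followed by a DMF quench in place of TMSCl, which gives the lithium aminoalkoxide adduct F9. Work-up with aq. NaHSO4 gives 3-(ArB-oxy)-2-formyl-5-methylphenyl N-isopropylcarbamate F10. Cleavage of the carbamate with DBU and Et2NH in MeCN comes back to the route at 26.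

**Further compounds**

F1 | step 9 | 1-bromo-3-(ArB-oxy)-2-lithio-5-methylbenzene | Cc1cc(Br)c([Li])c(Oc2c(CO[Si](C(C)C)(C(C)C)C(C)C)cc(OC)cc2OCC=C(C)C)c1
F2 | step 9 | [2-bromo-6-(ArB-oxy)-4-methylphenyl]trimethylsilane | Cc1cc(Br)c([Si](C)(C)C)c(Oc2c(CO[Si](C(C)C)(C(C)C)C(C)C)cc(OC)cc2OCC=C(C)C)c1
F3 | step 9 | 3-(ArB-oxy)-5-methyl-2-(trimethylsilyl)phenyllithium | Cc1cc([Li])c([Si](C)(C)C)c(Oc2c(CO[Si](C(C)C)(C(C)C)C(C)C)cc(OC)cc2OCC=C(C)C)c1
F4 | step 9 | lithium [3-(ArB-oxy)-5-methyl-2-(trimethylsilyl)phenyl]trimethoxyborate | [Li+].CO[B-](OC)(OC)c1cc(C)cc(Oc2c(CO[Si](C(C)C)(C(C)C)C(C)C)cc(OC)cc2OCC=C(C)C)c1[Si](C)(C)C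
F5 | step 6 | 1-bromo-3-[hydroxy(tosyloxy)iodo]-5-methylbenzene | Cc1cc(Br)cc(I(O)OS(=O)(=O)c2ccc(C)cc2)c1
F6 | step 6 | (3-bromo-5-methylphenyl)(2,4,6-trimethoxyphenyl)iodonium tosylate | Cc1cc(Br)cc([I+]c2c(OC)cc(OC)cc2OC)c1.Cc1ccc(S(=O)(=O)[O-])cc1
F7 | step 6 | 2-(3-bromo-5-methylphenoxy)-5-methoxy-3-(prenyloxy)benzaldehyde | Cc1cc(Br)cc(Oc2c(C=O)cc(OC)cc2OCC=C(C)C)c1
F8 | step 6 | [2-(3-bromo-5-methylphenoxy)-5-methoxy-3-(prenyloxy)phenyl]methanol | Cc1cc(Br)cc(Oc2c(CO)cc(OC)cc2OCC=C(C)C)c1
F9 | step 11 | lithium aminoalkoxide from addition of 17 to DMF | [Li+].Cc1cc(OC(=O)N(C(C)C)[Si](C)(C)C(C)(C)C)c(C([O-])N(C)C)c(Oc2c(CO[Si](C(C)C)(C(C)C)C(C)C)cc(OC)cc2OCC=C(C)C)c1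
F10 | step 11 | 3-(ArB-oxy)-2-formyl-5-methylphenyl N-isopropylcarbamate | Cc1cc(OC(=O)NC(C)C)c(C=O)c(Oc2c(CO[Si](C(C)C)(C(C)C)C(C)C)cc(OC)cc2OCC=C(C)C)c1
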